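**Plan**
1. Retrosynthetic cuts, in order:
   - The terminal =CH2 carbons of the two allyl groups are traded for one shared Z-CH=CH unit (reverse ethenolysis).
   - C5–C6 of cyclohexenone ring A goes back to the dienone.
   - The C4–O bond to aryl ring B is cut.
   - The central C=C of the resulting symmetric bis-phenol is cut (reverse homometathesis).
   - The aryl–allyl bond goes back to an allyl aryl ether (reverse Claisen).
2. Enabling feature: on ring A the C4 aryloxy and C6 allyl groups are 1,3-cis, and ring B carries its allyl group at C2', next to the ether carbon C1'. Joined tail to tail, the allyl groups close a ten-membered ring (O, C4, C5, C6, four bridge carbons, C2', C1'), and both halves become the same 2-allyl-4,5-dimethoxyphenol.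
3. Forward order: both six-membered rings are bought as arenes and the chain is joined by Z-selective homometathesis. The ten-membered ring arises as trivalent iodine dearomatises ring A. C5=C6 is then reduced and ethene reopens the ring.
4. Stereochemistry: C4 (R) comes from a C2-symmetric chiral diacetoxyiodoarene in the ring closure and is sharpened by a matched chiral copper hydride. C6 (S) comes from the bridge, which tolerates only the cis epimer.

Key step: step 6

Numbering: ring A has C1 (C=O), C2 (H), C3 (OMe), C4 (ketal carbon), C5 and C6 (allyl or bridge). Ring B has C1' (O) and C2' (allyl or bridge). This numbering is also used for the phenol precursors.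

Assumption: the sense of induction of iodane 9 and of the DTBM-SEGPHOS copper hydride cannot be derived for this ring system; the enantiomer written for 9 is taken to favour (R)-11, and the mirror-image iodane would be used otherwise. The ligand enantiomer is chosen to favour reduction of (R)-11.

Step 1
Reactants: 1 3,4-dimethoxyphenol; 2 allyl bromide
Product: 3 4-(allyloxy)-1,2-dimethoxybenzene
Conditions: K2CO3 (1.5 equiv), acetone, reflux
Reagents that add atoms: allyl bromide (2), C=CCBr
Why: Williamson ether synthesis, in which the phenoxide formed with K2CO3 displaces bromide from the unhindered allylic halide at oxygen and no stereocentre is involved.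

Step 2
Reactants: 3 4-(allyloxy)-1,2-dimethoxybenzene
Product: 5 2-allyl-4,5-dimethoxyphenyl acetate, via 2-allyl-4,5-dimethoxyphenol 4 (not isolated)
Conditions: PhNEt2, 200 °C; then 25 °C, Ac2O, DMAP (cat.)
Reagents that add atoms: acetic anhydride, CC(=O)OC(C)=O
Why: Aromatic Claisen rearrangement, in which the [3,3] shift goes to the open ortho position rather than to the one flanked by the 3-methoxy group, and acetylation in the same pot masks the acidic OH that could protonate the ruthenium–carbon chelate of the next catalyst.

Step 3
Reactants: 5 2-allyl-4,5-dimethoxyphenyl acetate (two molecules)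
Product: 6 (Z)-1,4-bis(2-acetoxy-4,5-dimethoxyphenyl)but-2-ene
Conditions: Z-selective cyclometalated Grubbs catalyst Ru(NO3)(=CH-C6H4-2-OiPr)[C,C-chelating 1-(adamantane-1,2-diyl)-3-(2,6-diisopropylphenyl)imidazolidin-2-ylidene] (1 mol %), THF (1 M), 35 °C, static vacuum
Reagents that add atoms: none
Why: Z-selective olefin homometathesis of an allylbenzene, the standard substrate class of this catalyst type, whose side-bound metallacyclobutane keeps both substituents away from the N-aryl group and so releases the cis alkene, while pumping off the volatile co-product drives conversion.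

Step 4
Reactants: 6 (Z)-1,4-bis(2-acetoxy-4,5-dimethoxyphenyl)but-2-ene
Product: 7 (Z)-1,4-bis(2-hydroxy-4,5-dimethoxyphenyl)but-2-ene
Conditions: K2CO3 (0.2 equiv), degassed MeOH, 0 to 25 °C, argon; aq NH4Cl
Reagents that add atoms: none
Why: Base-catalysed transesterification cleaves aryl acetates quickly without touching the methyl ethers or the Z-alkene, and exclusion of air protects the electron-rich phenoxide.

Step 5
Reactants: 8 (R,R)-2,2'-[(2-iodo-1,3-phenylene)bis(oxy)]bis[N-(2,4,6-trimethylphenyl)propanamide]
Product: 9 the corresponding (R,R)-(diacetoxyiodo)arene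
Conditions: AcOOH (35 wt % in AcOH), AcOH, 25 °C; crystallised and dried
Reagents that add atoms: peracetic acid, CC(=O)OO; acetic acid, CC(=O)O
Why: Classical peracid oxidation of an iodoarene from monovalent to trivalent iodine, which leaves the two lactamide stereocentres untouched and, run separately, keeps peracid away from the Z-alkene of 7.

Step 6
Reactants: 7 (Z)-1,4-bis(2-hydroxy-4,5-dimethoxyphenyl)but-2-ene; 9 (R,R)-(diacetoxyiodo)arene
Product: 11 (4R)-bridged dienone (ring A 3,4-dimethoxycyclohexa-2,5-dienone; C4–O–C1' ether to the 4,5-dimethoxyphenyl ring B; C6 and C2' joined by a Z-but-2-ene-1,4-diyl chain), via aryloxy(acetoxy)iodane 10 (not isolated)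
Conditions: 9 (1.05 equiv, syringe pump) into 7 (1 mM), 2,6-di-tert-butylpyridine (2.5 equiv), 4 Å MS, CH2Cl2–(CF3)2CHOH 9:1, −20 °C; Et3N-deactivated silica
Reagents that add atoms: none
Why: Proposed new method: one phenol of 7 displaces an acetate from trivalent iodine to give 10, and as iodoarene 8 leaves from O1 the charge building up at the methoxy-bearing para carbon C4 (a methoxy-oxocarbenium ion in the limit) is quenched by the ring B oxygen, whose proton goes to acetate. The closest known reactions are the PhI(OAc)2 oxidation of p-methoxyphenols in alcohols to quinone monoketals, its intramolecular form with tethered alcohols that gives cyclic mixed ketals, and enantioselective phenol dearomatisations with this class of C2-symmetric lactamide iodoarenes; a phenol as oxygen nucleophile, a ten-membered ring and asymmetric para attack have not been combined. The ten-membered ring (O, C4, C5, C6, four bridge carbons, C2', C1') closes in a formal 10-exo-trig mode on the C4=O+Me carbon and leaves C5=C6 as a trans-configured bridgehead alkene of a bicyclo[7.3.1]tridecane frame, a size at which bridgehead enones are stable. C4 is the only new stereocentre: in the associative pathway favoured by the CH2Cl2-rich medium and the low temperature, iodine lies over one face of ring A and ring B must attack the other, so the lactamide arms of 9 choose the face. The step needs oxygen over carbon attack, para over ortho attack and ring closure over oligomerisation: the C4 methoxy group localises the charge at C4, the nucleophilic carbons of ring B cannot reach C4 through the four-carbon bridge without greater strain, the Z-alkene folds ring B over ring A, and 1 mM concentration with slow addition of 9 holds back intermolecular capture. Because the two rings of 7 are identical it does not matter which one is oxidised, and the hindered pyridine takes up acetic acid so that the aryl ketal does not ionise again.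

Step 7
Reactants: 11 (4R)-bridged dienone
Product: 12 (4R,6S)-bridged enone (as 11 but C5–C6 saturated; bridge CH2 at C6 cis to the C4 aryloxy oxygen, H at C6 on the C4 methoxy face)
Conditions: Cu(OAc)2 (5 mol %), the enantiomer of DTBM-SEGPHOS (5.5 mol %) matched to (R)-11, (EtO)2MeSiH (1.2 equiv), t-BuOH (1.5 equiv), toluene, −20 °C, followed by chiral HPLC; pH 7 buffer
Reagents that add atoms: none
Why: Ligand-accelerated copper hydride conjugate reduction, in which hydride adds to C5 of the strained alkyl-substituted enone rather than to the deactivated methoxy-bearing vinylogous ester and from the ring A face not covered by the bridge, t-BuOH protonates the copper enolate at C6 on that same open face so that the bridge stays cis to the aryloxy group (6S, the trans-bridged epimer being far more strained), and the chiral ligand makes the reduction a kinetic resolution of the kind known for racemic cyclic enones, so that residual (S)-dienone is left behind.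

Step 8
Reactants: 12 (4R,6S)-bridged enone; 13 ethene
Product: 14 (4R,6S)-6-allyl-4-(2-allyl-4,5-dimethoxyphenoxy)-3,4-dimethoxycyclohex-2-en-1-one (CNP0352100.2)
Conditions: ethene (4 bar), second-generation Hoveyda–Grubbs catalyst RuCl2(SIMes)(=CH-C6H4-2-OiPr) (SIMes = 1,3-dimesitylimidazolidin-2-ylidene, 5 mol %), 1,4-benzoquinone (10 mol %), CH2Cl2 (5 mM), 25 °C; ethyl vinyl ether quench under ethene; Et3N-deactivated silica
Reagents that add atoms: ethene (13), C=C
Why: Ethenolysis (ring-opening cross metathesis), in which excess ethene and release of medium-ring strain shift the equilibrium to the open diene, the trisubstituted push–pull C2=C3 alkene is inert to the catalyst, benzoquinone suppresses ruthenium hydride migration of the allyl double bonds, and the neutral medium leaves C4 and C6 untouched.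

**Compound list**
1 | 3,4-dimethoxyphenol | COc1ccc(O)cc1OC | starting material
2 | allyl bromide | C=CCBr | starting material
3 | 4-(allyloxy)-1,2-dimethoxybenzene | C=CCOc1ccc(OC)c(OC)c1 | intermediate
4 | 2-allyl-4,5-dimethoxyphenol (not isolated) | C=CCc1cc(OC)c(OC)cc1O | intermediate
5 | 2-allyl-4,5-dimethoxyphenyl acetate | C=CCc1cc(OC)c(OC)cc1OC(C)=O | intermediate
6 | (Z)-1,4-bis(2-acetoxy-4,5-dimethoxyphenyl)but-2-ene | COc1cc(OC(C)=O)c(C/C=C\Cc2cc(OC)c(OC)cc2OC(C)=O)cc1OC | intermediate
7 | (Z)-1,4-bis(2-hydroxy-4,5-dimethoxyphenyl)but-2-ene | COc1cc(O)c(C/C=C\Cc2cc(OC)c(OC)cc2O)cc1OC | intermediate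
8 | (R,R)-2,2'-[(2-iodo-1,3-phenylene)bis(oxy)]bis[N-(2,4,6-trimethylphenyl)propanamide] | Ic1c(O[C@H](C)C(=O)Nc2c(C)cc(C)cc2C)cccc1O[C@H](C)C(=O)Nc1c(C)cc(C)cc1C | starting material
9 | (R,R)-(diacetoxyiodo)arene derived from 8 | CC(=O)OI(OC(C)=O)c1c(O[C@H](C)C(=O)Nc2c(C)cc(C)cc2C)cccc1O[C@H](C)C(=O)Nc1c(C)cc(C)cc1C | intermediate
10 | aryloxy(acetoxy)iodane: one phenol oxygen of 7 bound to the iodine of 9 in place of one acetate (not isolated) | COc1cc(O)c(C/C=C\Cc2cc(OC)c(OC)cc2OI(OC(C)=O)c2c(O[C@H](C)C(=O)Nc3c(C)cc(C)cc3C)cccc2O[C@H](C)C(=O)Nc2c(C)cc(C)cc2C)cc1OC | intermediate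
11 | (4R)-bridged dienone, ten-membered aryl ether ring with Z-alkene | COc1cc2c(cc1OC)O[C@]1(OC)C=C(C/C=C\C2)C(=O)C=C1OC | intermediate
12 | (4R,6S)-bridged enone, bridge cis across C4 and C6 | COc1cc2c(cc1OC)O[C@]1(OC)C[C@H](C/C=C\C2)C(=O)C=C1OC | intermediate
13 | ethene | C=C | starting material
14 | (4R,6S)-6-allyl-4-(2-allyl-4,5-dimethoxyphenoxy)-3,4-dimethoxycyclohex-2-en-1-one | C=CCc1cc(OC)c(OC)cc1O[C@]1(OC)C[C@H](CC=C)C(=O)C=C1OC | target

**Step count**
Total step count: 8. Longest linear sequence: 7 (steps 1–4 and 6–8). Step 5 prepares the oxidant.

**Steps most likely to fail**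

**Step 6.**
- Ring closure may lose to intermolecular capture.
- It may also lose to attack at the alkyl-bearing ortho carbon C6, which would close an eight-membered ring.
- The cation may collapse with traces of water or acetate.
- Facial selectivity may be low.

The fallback inverts the order of events and uses only known reactions.
- It sets out from phenol 4, obtained by working up step 2 before acetic anhydride is added.
- It comes back to the route at 11.

Sequence:
- Nucleophilic aromatic substitution of 4 on 4-fluoro-3-methoxybenzaldehyde (K2CO3, DMF, 110 °C) should give 4-(2-allyl-4,5-dimethoxyphenoxy)-3-methoxybenzaldehyde F1.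
- Acid Dakin oxidation (H2O2, catalytic H2SO4, MeOH) should give 4-(2-allyl-4,5-dimethoxyphenoxy)-3-methoxyphenol F2.
- Allyl bromide 2 and K2CO3 should give 1-allyl-2-[4-(allyloxy)-2-methoxyphenoxy]-4,5-dimethoxybenzene F3.
- Claisen rearrangement (PhNEt2, 200 °C) should give 2-allyl-4-(2-allyl-4,5-dimethoxyphenoxy)-5-methoxyphenol F4.
- PhI(OAc)2 in MeOH over NaHCO3 at 0 °C should give the open mixed ketal, racemic 2-allyl-4-(2-allyl-4,5-dimethoxyphenoxy)-4,5-dimethoxycyclohexa-2,5-dien-1-one F5. Here methanol, not the phenol, is the nucleophile.
- Ring-closing metathesis at high dilution with the catalyst of step 3 should give the racemic bridged dienone F6.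
- Separation of its enantiomers on a chiral stationary phase gives 11.

**Step 7.**
- Hydride delivery may go to the carbonyl group.
- It may go to the methoxy-bearing alkene, with loss of methoxide.
- The copper enolate may expel the aryloxide, with re-aromatisation.
- The two enantiomers may be reduced at similar rates.

The fallback sets out from 11 and comes back at 12.
- 1,4-Hydrosilylation with Et3SiH and RhCl(PPh3)3 (toluene, 40 °C) should give the isolable triethylsilyl dienol ether of the bridged enone F7.
- Bu4NF buffered with AcOH (THF, −78 °C) then frees the enolate for protonation under near-neutral conditions, with the bridge again imposing the cis outcome.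
- Enantiomeric purity would then rest on separating 11 on a chiral stationary phase before the reduction.

**Step 8.**
- The allyl double bonds may migrate into conjugation.
- Re-closure or oligomerisation may set in once ethene is released.
- Catalyst residues may ionise the aryl ketal.

The fallback sets out from 12 and comes back at 14 without metathesis.
- OsO4 (cat.) and N-methylmorpholine N-oxide (acetone–water, 0 °C) should dihydroxylate only the isolated Z-alkene, giving the bridged syn-diol mixture F8.
- NaIO4 on silica (CH2Cl2) should open the ring to the dialdehyde (4R,6S)-4-[4,5-dimethoxy-2-(2-oxoethyl)phenoxy]-3,4-dimethoxy-6-(2-oxoethyl)cyclohex-2-en-1-one F9.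
- Double Wittig methylenation with Ph3P=CH2, made from Ph3PCH3Br and KN(SiMe3)2 (THF, −78 °C), should convert both aldehydes faster than the vinylogous ester carbonyl and give 14.

**Further compounds**
F1 | step 6 | 4-(2-allyl-4,5-dimethoxyphenoxy)-3-methoxybenzaldehyde | C=CCc1cc(OC)c(OC)cc1Oc1ccc(C=O)cc1OC
F2 | step 6 | 4-(2-allyl-4,5-dimethoxyphenoxy)-3-methoxyphenol | C=CCc1cc(OC)c(OC)cc1Oc1ccc(O)cc1OC
F3 | step 6 | 1-allyl-2-[4-(allyloxy)-2-methoxyphenoxy]-4,5-dimethoxybenzene | C=CCOc1ccc(Oc2cc(OC)c(OC)cc2CC=C)c(OC)c1
F4 | step 6 | 2-allyl-4-(2-allyl-4,5-dimethoxyphenoxy)-5-methoxyphenol | C=CCc1cc(Oc2cc(OC)c(OC)cc2CC=C)c(OC)cc1O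
F5 | step 6 | racemic 2-allyl-4-(2-allyl-4,5-dimethoxyphenoxy)-4,5-dimethoxycyclohexa-2,5-dien-1-one | C=CCC1=CC(OC)(Oc2cc(OC)c(OC)cc2CC=C)C(OC)=CC1=O
F6 | step 6 | racemic bridged dienone | COc1cc2c(cc1OC)OC1(OC)C=C(C/C=C\C2)C(=O)C=C1OC
F7 | step 7 | triethylsilyl dienol ether of the bridged enone | COc1cc2c(cc1OC)O[C@]1(OC)CC(C/C=C\C2)=C(O[Si](CC)(CC)CC)C=C1OC
F8 | step 8 | bridged syn-diol mixture (carbinol configuration not defined) | COc1cc2c(cc1OC)O[C@]1(OC)C[C@H](CC(O)C(O)C2)C(=O)C=C1OC
F9 | step 8 | (4R,6S)-4-[4,5-dimethoxy-2-(2-oxoethyl)phenoxy]-3,4-dimethoxy-6-(2-oxoethyl)cyclohex-2-en-1-one | O=CCc1cc(OC)c(OC)cc1O[C@]1(OC)C[C@H](CC=O)C(=O)C=C1OC
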